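The central benzene ring is built last by a Diels–Alder benzannulation. A 1,1,3-trioxygenated diene carrying the 4-benzyloxybenzyl group on its terminal carbon supplies ring atoms C3 (OH), C4 (H), C5 (OMe) and C6 with its benzyl arm. An aryl ynone supplies C1 with the 3-methoxyphenethyl chain and C2 with the second benzyl carbon as an aroyl group. One operation therefore forms the C6–C1 and C2–C3 bonds, closes the ring and delivers the hydroxyl and methoxyl groups already differentiated. The ortho-hydroxy ketone is then deoxygenated and both benzyl ethers are removed by hydrogenolysis.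

Key step: step 6

Assumption: the SMILES string defines the target; the name is read as 2,6-bis(4-hydroxybenzyl)-3-hydroxy-3′,5-dimethoxybibenzyl (the repeated locant 3 is taken as a misprint), and the central ring is numbered C1–C6 as in that name.

Step 1
Reactants: 1 methyl acetoacetate; 2 4-(benzyloxy)benzyl chloride
Product: 4 methyl 5-[4-(benzyloxy)phenyl]-3-oxopentanoate, via acetoacetate dianion 3 (not isolated)
Conditions: NaH (1.1 equiv), THF, 0 °C; n-BuLi (1.05 equiv), 0 °C; then 2 (0.95 equiv), 0 °C to rt; aq. HCl quench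
Reagents that add atoms: none
Why: γ-Alkylation of an acetoacetate dianion, in which the terminal carbanion is far more nucleophilic than the stabilised central enolate and displaces the activated benzylic chloride by SN2, so only C4 of the acetoacetate is benzylated.

Step 2
Reactants: 4 methyl 5-[4-(benzyloxy)phenyl]-3-oxopentanoate
Product: 6 methyl (E)-5-[4-(benzyloxy)phenyl]-3-methoxypent-2-enoate, via dimethyl ketal 5 (not isolated)
Conditions: HC(OMe)3 (3 equiv), conc. H2SO4 (cat.), rt; then concentrate and heat at 120–130 °C under reduced pressure with TsOH (cat.)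
Reagents that add atoms: trimethyl orthoformate, COC(OC)OC
Why: Acid-catalysed ketalisation by the orthoester followed by thermal loss of methanol (enol ether formation) should give the conjugated β-methoxy enoate, the E isomer being favoured under acid equilibration, while the ester and benzyl ether are inert and the alkene geometry is erased later.

Step 3
Reactants: 6 methyl (E)-5-[4-(benzyloxy)phenyl]-3-methoxypent-2-enoate
Product: 8 {[(3Z)-5-[4-(benzyloxy)phenyl]-1,3-dimethoxypenta-1,3-dien-1-yl]oxy}trimethylsilane (ketene acetal geometry unspecified), via lithium dienolate 7 (not isolated)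
Conditions: LiN(i-Pr)2 (1.1 equiv, commercial solution), THF, −78 °C; Me3SiCl (1.3 equiv), −78 °C to rt; evaporate, take up in dry pentane, filter under Ar, concentrate; used crude
Reagents that add atoms: chlorotrimethylsilane, C[Si](C)(C)Cl
Why: Kinetic γ-deprotonation of the vinylogous carbonate by the hindered amide gives the extended dienolate, which the hard silyl chloride traps on oxygen (O-silylation to a ketene silyl acetal), the standard way to 1-alkoxy-1-silyloxy-3-alkoxy dienes; the benzyl group is expected trans to C2, outward in the s-cis diene.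

Step 4
Reactants: 9 1-(trimethylsilyl)propyne; 10 3-methoxybenzyl bromide
Product: 13 4-(3-methoxyphenyl)but-1-yne, via lithiated silylpropyne 11 (not isolated), via silylalkyne 12 (not isolated)
Conditions: 9 (1.2 equiv), n-BuLi (1.15 equiv), THF, −78 °C; then 10, −78 °C to rt; then MeOH, K2CO3 (0.2 equiv), rt, same flask
Reagents that add atoms: none
Why: Propargylic lithiation of the silyl-capped propyne and SN2 alkylation by the benzylic bromide (the bulky silyl group steers attack to the propargylic rather than the allenic terminus), followed by base-catalysed methanolysis of the alkynyl C–Si bond.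

Step 5
Reactants: 13 4-(3-methoxyphenyl)but-1-yne; 14 4-(benzyloxy)benzoyl chloride
Product: 15 1-[4-(benzyloxy)phenyl]-5-(3-methoxyphenyl)pent-2-yn-1-one
Conditions: PdCl2(PPh3)2 (2 mol %), CuI (4 mol %), Et3N (1.3 equiv), THF, rt, Ar
Reagents that add atoms: none
Why: Acyl Sonogashira coupling, in which the aroyl chloride adds oxidatively to zerovalent palladium, the copper acetylide transmetalates and reductive elimination gives the ynone at room temperature, mild enough to avoid conjugate addition of the amine.

Step 6
Reactants: 8 {[(3Z)-5-[4-(benzyloxy)phenyl]-1,3-dimethoxypenta-1,3-dien-1-yl]oxy}trimethylsilane; 15 1-[4-(benzyloxy)phenyl]-5-(3-methoxyphenyl)pent-2-yn-1-one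
Product: 18 [4-(benzyloxy)phenyl]{3-[4-(benzyloxy)benzyl]-6-hydroxy-4-methoxy-2-[2-(3-methoxyphenyl)ethyl]phenyl}methanone, via cyclohexadiene cycloadduct 16 (not isolated), via aryl silyl ether 17 (not isolated)
Conditions: 8 (2.5 equiv, two portions), toluene, 90 °C, sealed tube, Ar; then 1 M aq. HCl, THF, rt
Reagents that add atoms: none
Why: The electron-rich ketene-acetal diene adds to the electron-poor ynone in a polarised, asynchronous [4+2] cycloaddition (at the stepwise limit a vinylogous Mukaiyama–Michael addition followed by closure onto the allenolate, which gives the same adduct): the benzyl-bearing diene terminus bonds to the ynone β-carbon and the ketene-acetal carbon bonds to the α-carbon. The closest known reaction type is the Diels–Alder benzannulation of 1,1,3-trioxygenated silyloxy dienes with acetylenic ketones and esters to give resorcinol monoethers. The one ring closed is the central six-membered carbocycle, formed by intermolecular [4+2] closure between diene C1/C4 and the two alkyne carbons as a 1,4-cyclohexadiene bearing a mixed methyl silyl ketal, which aromatises by 1,4-loss of methanol and is desilylated in the acidic work-up. No stereocentre is set, because the two sp3 centres of the cycloadduct and the diene geometry vanish on aromatisation. The step needs regioselectivity, which the matched polarisation secures (largest HOMO coefficient at the diene terminus, largest LUMO coefficient at the ynone β-carbon), placing the aroyl group ortho to the new, hydrogen-bonded hydroxyl and the methoxyl meta to it. The hydrolytic work-up also turns any surviving mixed ketal into the dienone tautomer of the same phenol, so the OH/OMe assignment should hold without any later selective demethylation that could endanger the benzyl ethers.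

Step 7
Reactants: 18 [4-(benzyloxy)phenyl]{3-[4-(benzyloxy)benzyl]-6-hydroxy-4-methoxy-2-[2-(3-methoxyphenyl)ethyl]phenyl}methanone
Product: 21 2,4-bis[4-(benzyloxy)benzyl]-5-methoxy-3-[2-(3-methoxyphenyl)ethyl]phenol, via aryl ethyl carbonate 19 (not isolated), via ortho-quinone methide 20 (not isolated)
Conditions: ClCO2Et (1.2 equiv), Et3N (1.3 equiv), THF, 0 °C; filter; then NaBH4 (4 equiv), THF–H2O, 0 °C to rt
Reagents that add atoms: none
Why: Ortho-hydroxyl-assisted deoxygenation (carbonate activation, then borohydride reduction): hydride reduces the ketone, the benzylic alkoxide takes over the neighbouring carbonate, the phenoxide expels ethyl carbonate to form the ortho-quinone methide, and a second hydride adds at its exocyclic carbon to give the diarylmethane with all ethers untouched.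

Step 8
Reactants: 21 2,4-bis[4-(benzyloxy)benzyl]-5-methoxy-3-[2-(3-methoxyphenyl)ethyl]phenol
Product: 22 2,4-bis(4-hydroxybenzyl)-5-methoxy-3-[2-(3-methoxyphenyl)ethyl]phenol (the target)
Conditions: H2 (1 atm), 10% Pd/C, EtOAc–MeOH (1:1), rt
Reagents that add atoms: none
Why: Heterogeneous catalytic hydrogenolysis of the two aryl benzyl ethers; the aryl methyl ethers, the free phenol and the diarylmethane and bibenzyl C–C bonds are inert under these neutral conditions.

Compound list
1 | methyl acetoacetate | COC(=O)CC(C)=O | starting material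
2 | 4-(benzyloxy)benzyl chloride | ClCc1ccc(OCc2ccccc2)cc1 | starting material
3 | sodium lithium dianion of methyl acetoacetate | COC([O-])=CC([O-])=C.[Li+].[Na+] | intermediate
4 | methyl 5-[4-(benzyloxy)phenyl]-3-oxopentanoate | COC(=O)CC(=O)CCc1ccc(OCc2ccccc2)cc1 | intermediate
5 | methyl 5-[4-(benzyloxy)phenyl]-3,3-dimethoxypentanoate | COC(=O)CC(OC)(OC)CCc1ccc(OCc2ccccc2)cc1 | intermediate
6 | methyl (E)-5-[4-(benzyloxy)phenyl]-3-methoxypent-2-enoate | COC(=O)/C=C(/OC)CCc1ccc(OCc2ccccc2)cc1 | intermediate
7 | lithium 5-[4-(benzyloxy)phenyl]-1,3-dimethoxypenta-1,3-dien-1-olate | [Li+].COC([O-])=C/C(OC)=C/Cc1ccc(OCc2ccccc2)cc1 | intermediate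
8 | {[(3Z)-5-[4-(benzyloxy)phenyl]-1,3-dimethoxypenta-1,3-dien-1-yl]oxy}trimethylsilane (ketene acetal geometry unspecified) | COC(O[Si](C)(C)C)=C/C(OC)=C/Cc1ccc(OCc2ccccc2)cc1 | intermediate
9 | 1-(trimethylsilyl)propyne | CC#C[Si](C)(C)C | starting material
10 | 3-methoxybenzyl bromide | COc1cccc(CBr)c1 | starting material
11 | 3-lithio-1-(trimethylsilyl)propyne | [Li]CC#C[Si](C)(C)C | intermediate
12 | [4-(3-methoxyphenyl)but-1-yn-1-yl]trimethylsilane | COc1cccc(CCC#C[Si](C)(C)C)c1 | intermediate
13 | 4-(3-methoxyphenyl)but-1-yne | COc1cccc(CCC#C)c1 | intermediate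
14 | 4-(benzyloxy)benzoyl chloride | O=C(Cl)c1ccc(OCc2ccccc2)cc1 | starting material
15 | 1-[4-(benzyloxy)phenyl]-5-(3-methoxyphenyl)pent-2-yn-1-one | COc1cccc(CCC#CC(=O)c2ccc(OCc3ccccc3)cc2)c1 | intermediate
16 | [4-(benzyloxy)phenyl]{3-[4-(benzyloxy)benzyl]-4,6-dimethoxy-2-[2-(3-methoxyphenyl)ethyl]-6-(trimethylsiloxy)cyclohexa-1,4-dien-1-yl}methanone (mixture of diastereomers) | COC1(O[Si](C)(C)C)C=C(OC)C(Cc2ccc(OCc3ccccc3)cc2)C(CCc2cccc(OC)c2)=C1C(=O)c1ccc(OCc2ccccc2)cc1 | intermediate
17 | [4-(benzyloxy)phenyl]{3-[4-(benzyloxy)benzyl]-4-methoxy-2-[2-(3-methoxyphenyl)ethyl]-6-(trimethylsiloxy)phenyl}methanone | COc1cccc(CCc2c(C(=O)c3ccc(OCc4ccccc4)cc3)c(O[Si](C)(C)C)cc(OC)c2Cc2ccc(OCc3ccccc3)cc2)c1 | intermediate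
18 | [4-(benzyloxy)phenyl]{3-[4-(benzyloxy)benzyl]-6-hydroxy-4-methoxy-2-[2-(3-methoxyphenyl)ethyl]phenyl}methanone | COc1cccc(CCc2c(C(=O)c3ccc(OCc4ccccc4)cc3)c(O)cc(OC)c2Cc2ccc(OCc3ccccc3)cc2)c1 | intermediate
19 | 2-[4-(benzyloxy)benzoyl]-4-[4-(benzyloxy)benzyl]-5-methoxy-3-[2-(3-methoxyphenyl)ethyl]phenyl ethyl carbonate | COc1cccc(CCc2c(C(=O)c3ccc(OCc4ccccc4)cc3)c(OC(=O)OCC)cc(OC)c2Cc2ccc(OCc3ccccc3)cc2)c1 | intermediate
20 | 6-[4-(benzyloxy)benzylidene]-4-[4-(benzyloxy)benzyl]-3-methoxy-5-[2-(3-methoxyphenyl)ethyl]cyclohexa-2,4-dien-1-one (exocyclic geometry unspecified) | COC1=CC(=O)C(=Cc2ccc(OCc3ccccc3)cc2)C(CCc2cccc(OC)c2)=C1Cc1ccc(OCc2ccccc2)cc1 | intermediate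
21 | 2,4-bis[4-(benzyloxy)benzyl]-5-methoxy-3-[2-(3-methoxyphenyl)ethyl]phenol | COc1cccc(CCc2c(Cc3ccc(OCc4ccccc4)cc3)c(O)cc(OC)c2Cc2ccc(OCc3ccccc3)cc2)c1 | intermediate
22 | 2,4-bis(4-hydroxybenzyl)-5-methoxy-3-[2-(3-methoxyphenyl)ethyl]phenol (2,6-bis(4-hydroxybenzyl)-3-hydroxy-3′,5-dimethoxybibenzyl) | COc1cccc(CCc2c(Cc3ccc(O)cc3)c(O)cc(OC)c2Cc2ccc(O)cc2)c1 | target

Total steps: 8. Longest linear sequence: 6 steps (steps 1, 2, 3, 6, 7 and 8).

Steps most likely to fail

Step 6. The cycloaddition joins a 4-substituted diene to an internal, β-alkylated aryl ynone and may be slow enough that thermal decomposition or adventitious hydrolysis of the ketene silyl acetal outruns ring formation. The fallback sets out from alkyne 13 and diene 8 and replaces the aroyl activator by a smaller, more electrophilic formyl group. Formylation of 13 (n-BuLi, THF, −78 °C; DMF; buffered aqueous quench) should give 5-(3-methoxyphenyl)pent-2-ynal F1. Cycloaddition of F1 with 8 (toluene, rt to 50 °C, then dilute HCl) should give 3-[4-(benzyloxy)benzyl]-6-hydroxy-4-methoxy-2-[2-(3-methoxyphenyl)ethyl]benzaldehyde F2. Addition of commercial 4-BnOC6H4MgBr (3 equiv, THF, 0 °C; the first equivalent deprotonates the phenol) should give the racemic ortho-hydroxybenzhydrol [4-(benzyloxy)phenyl]{3-[4-(benzyloxy)benzyl]-6-hydroxy-4-methoxy-2-[2-(3-methoxyphenyl)ethyl]phenyl}methanol F3. Ionic hydrogenation of F3 (Et3SiH, CF3CO2H, CH2Cl2, 0 °C), through the doubly benzylic oxygen-stabilised cation, should give the diarylmethane. The fallback returns to the route at compound 21.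

Step 3. γ-Deprotonation of the fully substituted β-methoxy enoate may be incomplete, or may deliver the dienolate with the benzyl group turned inward, so that the isolated ketene silyl acetal is impure or unreactive. The fallback sets out from β-keto ester 4 and uses the bis-silyl diene class, which is well established for γ-substituted acetoacetates. Silylation of 4 (Me3SiCl, Et3N, hexane, rt) should give methyl 5-[4-(benzyloxy)phenyl]-3-(trimethylsiloxy)pent-2-enoate F4. Deprotonation and silylation of F4 (LiN(i-Pr)2, THF, −78 °C; Me3SiCl) should give 5-[4-(benzyloxy)phenyl]-1-methoxy-1,3-bis(trimethylsiloxy)penta-1,3-diene F5. Cycloaddition of F5 with ynone 15 under the conditions of step 6 should give the resorcinol ketone [4-(benzyloxy)phenyl]{3-[4-(benzyloxy)benzyl]-4,6-dihydroxy-2-[2-(3-methoxyphenyl)ethyl]phenyl}methanone F6. Selective O-methylation of the non-chelated hydroxyl para to the carbonyl (MeI 1.05 equiv, K2CO3, acetone, rt; the ortho hydroxyl is held back by its hydrogen bond to the ketone) returns to the route at compound 18.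

Step 7. Cleavage of the aryl carbonate by borohydride or hydroxide may compete with hydride delivery to the hindered, doubly ortho-substituted and electron-rich diaryl ketone, regenerating the unreactive hydrogen-bonded phenol. The fallback sets out from 18 and replaces the hydride/quinone methide pathway by a cationic one. Ionic hydrogenation of 18 itself (Et3SiH in excess, CF3CO2H, CH2Cl2, rt, or BF3·OEt2 in place of the acid) proceeds through the protonated ketone and the oxygen-stabilised diarylmethyl cation. It should give the diarylmethane directly and returns to the route at compound 21. Any partial loss of a benzyl ether under the acid would be harmless, because step 8 removes both. No new compound is formed.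

Further compounds
F1 | step 6 | 5-(3-methoxyphenyl)pent-2-ynal | COc1cccc(CCC#CC=O)c1
F2 | step 6 | 3-[4-(benzyloxy)benzyl]-6-hydroxy-4-methoxy-2-[2-(3-methoxyphenyl)ethyl]benzaldehyde | COc1cccc(CCc2c(C=O)c(O)cc(OC)c2Cc2ccc(OCc3ccccc3)cc2)c1
F3 | step 6 | [4-(benzyloxy)phenyl]{3-[4-(benzyloxy)benzyl]-6-hydroxy-4-methoxy-2-[2-(3-methoxyphenyl)ethyl]phenyl}methanol (racemic) | COc1cccc(CCc2c(C(O)c3ccc(OCc4ccccc4)cc3)c(O)cc(OC)c2Cc2ccc(OCc3ccccc3)cc2)c1
F4 | step 3 | methyl 5-[4-(benzyloxy)phenyl]-3-(trimethylsiloxy)pent-2-enoate (E/Z mixture) | COC(=O)C=C(O[Si](C)(C)C)CCc1ccc(OCc2ccccc2)cc1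
F5 | step 3 | 5-[4-(benzyloxy)phenyl]-1-methoxy-1,3-bis(trimethylsiloxy)penta-1,3-diene (geometry unspecified) | COC(O[Si](C)(C)C)=CC(O[Si](C)(C)C)=CCc1ccc(OCc2ccccc2)cc1
F6 | step 3 | [4-(benzyloxy)phenyl]{3-[4-(benzyloxy)benzyl]-4,6-dihydroxy-2-[2-(3-methoxyphenyl)ethyl]phenyl}methanone | COc1cccc(CCc2c(C(=O)c3ccc(OCc4ccccc4)cc3)c(O)cc(O)c2Cc2ccc(OCc3ccccc3)cc2)c1
F0 | step 7 | none | none
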